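**Plan**

- Retrosynthesis: after removal of the acid-labile protecting groups, ring C is cut at three bonds (O1–C8a, C4a–C4, O1–C2). This divides the flavone into a ring A aryne and a ring B 2,3-dimethoxyacrylic acid. The acid is cut at the acyl C–C bond of a β-keto ester, and ring B at its two benzylic C–C bonds.
- Enabling feature: in ring A the adjacent carbons C8a and C4a carry O1 and the C4 carbonyl, C5 beside C4a carries oxygen and C8 beside C8a carries only hydrogen. This is the pattern produced when an oxygen nucleophile and then an acyl group add across a 3-alkoxybenzyne.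
- Forward: ring B is equipped first (prenyl by copper-catalysed allylation, side chain by B-alkyl Suzuki coupling) and extended to the acrylic acid by enolate acylation and O-methylation. Ring A is prepared as an ortho-silylaryl triflate. Ring C is closed last, followed by one global deprotection.
- Stereochemistry: the single stereocentre (S, side chain) comes from methyl (R)-3-hydroxy-2-methylpropanoate. Its ester carbon becomes the chain CH2, so the descriptor changes to S although no bond at the stereocentre is touched.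

Key step: step 16

Remark: Ar = 4-(methoxymethoxy)-3-[(3S)-3-methyl-4-(trityloxy)butyl]-5-(3-methylbut-2-en-1-yl)phenyl and trityl = triphenylmethyl; the β-keto ester is an epimer mixture at its α-carbon and the enol ethers derived from it are E/Z mixtures, which both converge in the annulation, so their SMILES leave these elements open.

**Route**

Step 1
Reactants: 1 methyl (R)-3-hydroxy-2-methylpropanoate
Product: 2 methyl (R)-2-methyl-3-(trityloxy)propanoate
Conditions: TrCl, Et3N, DMAP (cat.), CH2Cl2, 0 °C → rt
Reagents that add atoms: trityl chloride, ClC(c1ccccc1)(c1ccccc1)c1ccccc1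
Why: O-tritylation of the primary alcohol through the trityl cation (SN1 etherification) does not touch the α-stereocentre and gives an ether that is stable to fluoride and base yet cleaved by dilute acid.

Step 2
Reactants: 2 methyl (R)-2-methyl-3-(trityloxy)propanoate
Product: 3 (R)-2-methyl-3-(trityloxy)propanal
Conditions: i-Bu2AlH (1.1 equiv), CH2Cl2, −78 °C; aq. potassium sodium tartrate
Reagents that add atoms: none
Why: Partial ester reduction with i-Bu2AlH at −78 °C stops at the aluminium hemiacetal, which releases the aldehyde only on work-up, and the cold non-basic medium keeps the α-stereocentre intact.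

Step 3
Reactants: 3 (R)-2-methyl-3-(trityloxy)propanal
Product: 4 (2S)-2-methylbut-3-en-1-yl trityl ether
Conditions: Ph3PCH3Br, KN(SiMe3)2, THF, 0 °C; then 3, −78 → 0 °C
Reagents that add atoms: methyltriphenylphosphonium bromide, C[P+](c1ccccc1)(c1ccccc1)c1ccccc1.[Br-]
Why: Wittig methylenation with the preformed ylide at low temperature should outrun enolisation of the α-branched aldehyde, so the stereocentre is carried over and only its descriptor changes (R to S) through the priority rules.

Step 4
Reactants: 5 methyl 4-hydroxy-3,5-diiodobenzoate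
Product: 6 methyl 3,5-diiodo-4-(methoxymethoxy)benzoate
Conditions: MOMCl, i-Pr2NEt, CH2Cl2, 0 °C → rt
Reagents that add atoms: chloromethyl methyl ether, COCCl
Why: O-alkylation of the acidic 2,6-diiodophenol with the highly reactive chloromethyl ether (MOM protection) should proceed despite the two flanking iodines.

Step 5
Reactants: 6 methyl 3,5-diiodo-4-(methoxymethoxy)benzoate
Product: 8 methyl 3-iodo-4-(methoxymethoxy)-5-(3-methylbut-2-en-1-yl)benzoate, via arylmagnesium chloride 7 (not isolated)
Conditions: i-PrMgCl·LiCl (1.05 equiv), THF, −40 °C; CuBr·SMe2 (10 mol%), prenyl bromide, −40 → 0 °C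
Reagents that add atoms: 1-bromo-3-methylbut-2-ene, CC(C)=CCBr
Why: Iodine–magnesium exchange at −40 °C tolerates the ester and stops after one exchange because the first C–Mg bond deactivates the ring, and the copper-catalysed allylic substitution of prenyl bromide takes place at the primary carbon (SN2 mode) to give the linear prenyl group.

Step 6
Reactants: 4 (2S)-2-methylbut-3-en-1-yl trityl ether; 8 methyl 3-iodo-4-(methoxymethoxy)-5-(3-methylbut-2-en-1-yl)benzoate
Product: 10 methyl 4-(methoxymethoxy)-3-[(3S)-3-methyl-4-(trityloxy)butyl]-5-(3-methylbut-2-en-1-yl)benzoate (Ar–CO2Me), via B-alkyl-9-BBN adduct 9 (not isolated)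
Conditions: 4 (slight excess over borane), 9-BBN, THF, rt; then 8, PdCl2(dppf) (5 mol%), aq. K3PO4, DMF, 50 °C
Reagents that add atoms: none
Why: B-alkyl Suzuki–Miyaura coupling, in which anti-Markovnikov hydroboration of the terminal alkene and palladium-catalysed coupling with the aryl iodide form the aryl–CH2 bond without affecting the stereocentre, the trisubstituted prenyl alkene or the ester.

Step 7
Reactants: 10 Ar–CO2Me
Product: 11 4-(methoxymethoxy)-3-[(3S)-3-methyl-4-(trityloxy)butyl]-5-(3-methylbut-2-en-1-yl)benzoic acid (Ar–CO2H)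
Conditions: LiOH, THF/MeOH/H2O, 40 °C; aq. citric acid to pH 4
Reagents that add atoms: lithium hydroxide, [Li+].[OH-]
Why: Saponification of the unhindered methyl benzoate, with MOM and trityl ethers stable to base and a work-up kept at pH 4.

Step 8
Reactants: 12 methoxyacetic acid
Product: 13 prop-2-en-1-yl methoxyacetate
Conditions: allyl bromide, K2CO3, DMF, rt
Reagents that add atoms: allyl bromide, C=CCBr
Why: SN2 O-alkylation of the carboxylate gives the allyl ester, chosen because it can later be removed under neutral palladium catalysis.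

Step 9
Reactants: 11 Ar–CO2H; 13 prop-2-en-1-yl methoxyacetate
Product: 16 prop-2-en-1-yl 2-methoxy-3-oxo-3-Ar-propanoate (mixture of C2 epimers), via acyl imidazole 14 (not isolated), via lithium enolate 15 (not isolated)
Conditions: 11, CDI, THF, rt; added to 13 + LiN(SiMe3)2 (3 equiv each), THF, −78 → −40 °C; AcOH quench
Reagents that add atoms: none
Why: Crossed Claisen-type C-acylation of a lithium ester enolate by an acyl imidazole, in which excess enolate deprotonates the product and the liberated imidazole so that the reaction stops at the β-keto ester.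

Step 10
Reactants: 16 prop-2-en-1-yl 2-methoxy-3-oxo-3-Ar-propanoate
Product: 18 prop-2-en-1-yl 2,3-dimethoxy-3-Ar-prop-2-enoate (E/Z mixture), via potassium enolate 17 (not isolated)
Conditions: KN(SiMe3)2, 18-crown-6, THF, −78 °C; MeOTf, −78 → −20 °C
Reagents that add atoms: methyl trifluoromethanesulfonate, COS(=O)(=O)C(F)(F)F
Why: O-alkylation of a β-keto ester enolate, where the crown-separated potassium enolate, the hard methyl electrophile and the fully substituted α-carbon should direct methylation to oxygen.

Step 11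
Reactants: 18 prop-2-en-1-yl 2,3-dimethoxy-3-Ar-prop-2-enoate
Product: 19 2,3-dimethoxy-3-Ar-prop-2-enoic acid (E/Z mixture)
Conditions: Pd(PPh3)4 (5 mol%), HCO2H, Et3N (in excess over HCO2H), THF, rt; pH 5 buffer work-up
Reagents that add atoms: none
Why: Palladium-catalysed deallylation (Tsuji–Trost ionisation to the π-allyl complex, reduced by formate to propene) frees the acid under near-neutral, non-nucleophilic conditions that spare the enol ether, the MOM and trityl ethers and the prenyl alkene.

Step 12
Reactants: 20 2-methoxybenzene-1,3-diol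
Product: 21 2-methoxy-1,3-bis(methoxymethoxy)benzene
Conditions: MOMCl (2.5 equiv), i-Pr2NEt, CH2Cl2, 0 °C → rt
Reagents that add atoms: chloromethyl methyl ether, COCCl
Why: Double MOM protection by phenol O-alkylation masks the two hydroxyls that become the C5 and C7 hydroxyls of the target.

Step 13
Reactants: 21 2-methoxy-1,3-bis(methoxymethoxy)benzene
Product: 23 4-methoxy-3,5-bis(methoxymethoxy)phenol, via arylboronic ester 22 (not isolated)
Conditions: B2pin2, [Ir(OMe)(cod)]2 (1.5 mol%), dtbpy (3 mol%), THF, 80 °C; then 30% H2O2, aq. NaOH, 0 °C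
Reagents that add atoms: hydrogen peroxide, OO
Why: Iridium-catalysed C–H borylation (Hartwig–Miyaura type) is sterically controlled and should attack only C5 of the 1,2,3-trisubstituted arene, the one C–H with no ortho substituent, and oxidation of the boronate in the same flask gives the symmetric phenol.

Step 14
Reactants: 23 4-methoxy-3,5-bis(methoxymethoxy)phenol
Product: 24 2-bromo-4-methoxy-3,5-bis(methoxymethoxy)phenol
Conditions: NBS (1.0 equiv), CH2Cl2, −78 → −40 °C
Reagents that add atoms: N-bromosuccinimide, O=C1CCC(=O)N1Br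
Why: Electrophilic aromatic bromination ortho to the free hydroxyl, where the two ortho positions are equivalent and the para position is blocked, so one equivalent of NBS can give only this monobromide.

Step 15
Reactants: 24 2-bromo-4-methoxy-3,5-bis(methoxymethoxy)phenol
Product: 27 4-methoxy-3,5-bis(methoxymethoxy)-2-(trimethylsilyl)phenyl trifluoromethanesulfonate, via aryl trimethylsilyl ether 25 (not isolated), via lithium phenoxide 26 (not isolated)
Conditions: HN(SiMe3)2, THF, 65 °C, evaporate; n-BuLi, THF, −78 °C; Tf2O, −78 °C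
Reagents that add atoms: hexamethyldisilazane, C[Si](C)(C)N[Si](C)(C)C; trifluoromethanesulfonic anhydride, O=S(=O)(OS(=O)(=O)C(F)(F)F)C(F)(F)F
Why: O-silylation, bromine–lithium exchange and 1,3 O→C silyl migration (retro-Brook rearrangement) place the silyl group on the carbon between the phenoxide and the MOM ether, and triflation of the phenoxide then gives the ortho-silylaryl triflate.

Step 16
Reactants: 19 2,3-dimethoxy-3-Ar-prop-2-enoic acid; 27 4-methoxy-3,5-bis(methoxymethoxy)-2-(trimethylsilyl)phenyl trifluoromethanesulfonate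
Product: 31 2-Ar-3,6-dimethoxy-5,7-bis(methoxymethoxy)-4H-chromen-4-one, via caesium carboxylate 28 (not isolated), via aryne 29 (not isolated), via caesium 2-acylphenoxide 30 (not isolated)
Conditions: 19, Cs2CO3 (0.5 equiv), MeOH, rt, evaporate and dry; 27 (1.5 equiv), CsF (3 equiv), THF, 80 °C (sealed)
Reagents that add atoms: none
Why: Proposed new method: fluoride removes the silyl group of 27 and triflate departs to give aryne 29, carboxylate 28 adds through oxygen to the aryne carbon remote from the C5 oxygen (C8a), the aryl anion generated at C4a attacks the adjacent ester carbonyl through a four-membered alkoxide (an anionic Fries-type 1,3 O→C acyl shift, making C4a–C4) and opens to phenoxide 30, which adds to the β-carbon of the β-methoxy enone and expels methoxide (O1–C2). The closest known reaction types are the insertion of arynes into the C–O bond of carboxylic acids to give ortho-hydroxyaryl ketones, the aryne–salicylate annulation to xanthones and the base-induced closure of 2′-hydroxy-β-alkoxychalcones to flavones. Ring C closes by a 6-endo-trig oxa-Michael addition followed by elimination, so both alkene isomers of the acid should give the same flavone, and no stereocentre is created. The step needs regioselective addition to the unsymmetrical aryne, which the methoxymethoxy group beside the triple bond should secure through its inductive effect (attack at the distal carbon, anion stabilised next to oxygen), and it needs the acyl shift to outrun protonation or conjugate addition of the aryl anion, which the preformed caesium carboxylate in aprotic THF and the s-trans ester conformation (carbonyl carbon rather than β-carbon next to the anion) should favour.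

Step 17
Reactants: 31 2-Ar-3,6-dimethoxy-5,7-bis(methoxymethoxy)-4H-chromen-4-one
Product: 32 5,7-dihydroxy-2-{4-hydroxy-3-[(3S)-4-hydroxy-3-methylbutyl]-5-(3-methylbut-2-en-1-yl)phenyl}-3,6-dimethoxy-4H-chromen-4-one
Conditions: 3 M aq. HCl, MeOH, 45 °C
Reagents that add atoms: none
Why: Acid-catalysed acetal cleavage removes the three aryl MOM ethers and methanolysis through the trityl cation frees the primary alcohol in the same operation, with dilute acid and moderate temperature chosen so that the prenyl group beside the new 4′-hydroxyl is not cyclised to a chroman.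

**Compound list**

1 | methyl (R)-3-hydroxy-2-methylpropanoate | COC(=O)[C@H](C)CO | starting material
2 | methyl (R)-2-methyl-3-(trityloxy)propanoate | COC(=O)[C@H](C)COC(c1ccccc1)(c1ccccc1)c1ccccc1 | intermediate
3 | (R)-2-methyl-3-(trityloxy)propanal | O=C[C@H](C)COC(c1ccccc1)(c1ccccc1)c1ccccc1 | intermediate
4 | (2S)-2-methylbut-3-en-1-yl trityl ether | C=C[C@H](C)COC(c1ccccc1)(c1ccccc1)c1ccccc1 | intermediate
5 | methyl 4-hydroxy-3,5-diiodobenzoate | COC(=O)c1cc(I)c(O)c(I)c1 | starting material
6 | methyl 3,5-diiodo-4-(methoxymethoxy)benzoate | COC(=O)c1cc(I)c(OCOC)c(I)c1 | intermediate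
7 | [3-iodo-5-(methoxycarbonyl)-2-(methoxymethoxy)phenyl]magnesium chloride | COC(=O)c1cc(I)c(OCOC)c([Mg]Cl)c1 | intermediate
8 | methyl 3-iodo-4-(methoxymethoxy)-5-(3-methylbut-2-en-1-yl)benzoate | COC(=O)c1cc(I)c(OCOC)c(CC=C(C)C)c1 | intermediate
9 | 9-[(3S)-3-methyl-4-(trityloxy)butyl]-9-borabicyclo[3.3.1]nonane | B1(CC[C@H](C)COC(c2ccccc2)(c2ccccc2)c2ccccc2)C2CCCC1CCC2 | intermediate
10 | methyl 4-(methoxymethoxy)-3-[(3S)-3-methyl-4-(trityloxy)butyl]-5-(3-methylbut-2-en-1-yl)benzoate | COC(=O)c1cc(CC=C(C)C)c(OCOC)c(CC[C@H](C)COC(c2ccccc2)(c2ccccc2)c2ccccc2)c1 | intermediate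
11 | 4-(methoxymethoxy)-3-[(3S)-3-methyl-4-(trityloxy)butyl]-5-(3-methylbut-2-en-1-yl)benzoic acid | OC(=O)c1cc(CC=C(C)C)c(OCOC)c(CC[C@H](C)COC(c2ccccc2)(c2ccccc2)c2ccccc2)c1 | intermediate
12 | methoxyacetic acid | COCC(=O)O | starting material
13 | prop-2-en-1-yl methoxyacetate | COCC(=O)OCC=C | intermediate
14 | 1H-imidazol-1-yl aryl ketone of acid 11 (Ar–CO–imidazol-1-yl) | O=C(n1ccnc1)c1cc(CC=C(C)C)c(OCOC)c(CC[C@H](C)COC(c2ccccc2)(c2ccccc2)c2ccccc2)c1 | intermediate
15 | lithium 2-methoxy-1-(prop-2-en-1-yloxy)ethen-1-olate | [Li+].[O-]C(=COC)OCC=C | intermediate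
16 | prop-2-en-1-yl 2-methoxy-3-oxo-3-Ar-propanoate (C2 epimers) | C=CCOC(=O)C(OC)C(=O)c1cc(CC=C(C)C)c(OCOC)c(CC[C@H](C)COC(c2ccccc2)(c2ccccc2)c2ccccc2)c1 | intermediate
17 | potassium enolate of 16 | [K+].[O-]C(=C(OC)C(=O)OCC=C)c1cc(CC=C(C)C)c(OCOC)c(CC[C@H](C)COC(c2ccccc2)(c2ccccc2)c2ccccc2)c1 | intermediate
18 | prop-2-en-1-yl 2,3-dimethoxy-3-Ar-prop-2-enoate (E/Z) | C=CCOC(=O)C(OC)=C(OC)c1cc(CC=C(C)C)c(OCOC)c(CC[C@H](C)COC(c2ccccc2)(c2ccccc2)c2ccccc2)c1 | intermediate
19 | 2,3-dimethoxy-3-Ar-prop-2-enoic acid (E/Z) | OC(=O)C(OC)=C(OC)c1cc(CC=C(C)C)c(OCOC)c(CC[C@H](C)COC(c2ccccc2)(c2ccccc2)c2ccccc2)c1 | intermediate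
20 | 2-methoxybenzene-1,3-diol | COc1c(O)cccc1O | starting material
21 | 2-methoxy-1,3-bis(methoxymethoxy)benzene | COCOc1cccc(OCOC)c1OC | intermediate
22 | 2-[4-methoxy-3,5-bis(methoxymethoxy)phenyl]-4,4,5,5-tetramethyl-1,3,2-dioxaborolane | COCOc1cc(B2OC(C)(C)C(C)(C)O2)cc(OCOC)c1OC | intermediate
23 | 4-methoxy-3,5-bis(methoxymethoxy)phenol | COCOc1cc(O)cc(OCOC)c1OC | intermediate
24 | 2-bromo-4-methoxy-3,5-bis(methoxymethoxy)phenol | COCOc1cc(O)c(Br)c(OCOC)c1OC | intermediate
25 | [2-bromo-4-methoxy-3,5-bis(methoxymethoxy)phenoxy]trimethylsilane | COCOc1cc(O[Si](C)(C)C)c(Br)c(OCOC)c1OC | intermediate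
26 | lithium 4-methoxy-3,5-bis(methoxymethoxy)-2-(trimethylsilyl)phenoxide | [Li+].[O-]c1cc(OCOC)c(OC)c(OCOC)c1[Si](C)(C)C | intermediate
27 | 4-methoxy-3,5-bis(methoxymethoxy)-2-(trimethylsilyl)phenyl trifluoromethanesulfonate | COCOc1cc(OS(=O)(=O)C(F)(F)F)c([Si](C)(C)C)c(OCOC)c1OC | intermediate
28 | caesium 2,3-dimethoxy-3-Ar-prop-2-enoate (E/Z) | [Cs+].[O-]C(=O)C(OC)=C(OC)c1cc(CC=C(C)C)c(OCOC)c(CC[C@H](C)COC(c2ccccc2)(c2ccccc2)c2ccccc2)c1 | intermediate
29 | 1,2-didehydro-4-methoxy-3,5-bis(methoxymethoxy)benzene (aryne) | COCOC1=CC#CC(OCOC)=C1OC | intermediate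
30 | caesium 2-(2,3-dimethoxy-3-Ar-prop-2-enoyl)-4-methoxy-3,5-bis(methoxymethoxy)phenoxide | [Cs+].[O-]c1cc(OCOC)c(OC)c(OCOC)c1C(=O)C(OC)=C(OC)c1cc(CC=C(C)C)c(OCOC)c(CC[C@H](C)COC(c2ccccc2)(c2ccccc2)c2ccccc2)c1 | intermediate
31 | 2-{4-(methoxymethoxy)-3-[(3S)-3-methyl-4-(trityloxy)butyl]-5-(3-methylbut-2-en-1-yl)phenyl}-3,6-dimethoxy-5,7-bis(methoxymethoxy)-4H-chromen-4-one | COc1c(OCOC)cc2oc(-c3cc(CC=C(C)C)c(OCOC)c(CC[C@H](C)COC(c4ccccc4)(c4ccccc4)c4ccccc4)c3)c(OC)c(=O)c2c1OCOC | intermediate
32 | 5,7-dihydroxy-2-{4-hydroxy-3-[(3S)-4-hydroxy-3-methylbutyl]-5-(3-methylbut-2-en-1-yl)phenyl}-3,6-dimethoxy-4H-chromen-4-one | COc1c(O)cc2oc(-c3cc(CC=C(C)C)c(O)c(CC[C@H](C)CO)c3)c(OC)c(=O)c2c1O | target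

**Step count**

Total step count: 17. Longest linear sequence: 10 steps (steps 1, 2, 3, 6, 7, 9, 10, 11, 16, 17).

**Steps most likely to fail**

Step 16. The aryl anion formed after O-arylation may be protonated before the acyl shift, which would stop the sequence at simple O-arylation. Addition may also occur with the wrong orientation on the aryne, and the excess aryne may undergo an ene reaction with the prenyl group. The fallback sets out from 24 and 19 and returns to the route at 31, using only known reaction types. Esterification (EDC, DMAP, CH2Cl2) should give 2-bromo-4-methoxy-3,5-bis(methoxymethoxy)phenyl 2,3-dimethoxy-3-Ar-prop-2-enoate F1. Bromine–lithium exchange (t-BuLi, THF, −100 °C) then generates the same ortho anion at a position fixed by the bromine and triggers the anionic Fries-type 1,3 O→C acyl migration. This leads to lithium 2-(2,3-dimethoxy-3-Ar-prop-2-enoyl)-4-methoxy-3,5-bis(methoxymethoxy)phenoxide F2. On warming, F2 closes ring C by the same addition–elimination with loss of methoxide and delivers 31.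

Step 10. Methylation may take place at the α-carbon instead of the enolate oxygen, or the hindered enolate may react incompletely. The fallback sets out from 16 and returns at 19, separating the O-functionalisation from the introduction of the methoxy group. Enol sulfonylation (TsCl, N-methylimidazole, Et3N, CH2Cl2), which is reliably O-selective, should give prop-2-en-1-yl 2-methoxy-3-Ar-3-(tosyloxy)prop-2-enoate F3. Addition–elimination with NaOMe in MeOH replaces the tosylate by methoxide and at the same time transesterifies the allyl ester, giving methyl 2,3-dimethoxy-3-Ar-prop-2-enoate F4. Attack of methoxide at sulfur would only return the enolate of 16. Mild saponification of F4 (LiOH, THF/H2O) gives 19.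

Step 14. The very electron-rich phenol may be brominated twice or oxidised towards a quinone instead of being monobrominated. The fallback sets out from 23 and returns at 27, avoiding electrophilic halogenation altogether by directed ortho-metalation. Addition of the phenol to isopropyl isocyanate (Et3N, CH2Cl2) gives 4-methoxy-3,5-bis(methoxymethoxy)phenyl N-(propan-2-yl)carbamate F5. N-Silylation in the flask (t-BuMe2SiOTf, TMEDA), ortho-lithiation (n-BuLi, TMEDA, −78 °C; both ortho positions are equivalent) and quenching with Me3SiCl give 4-methoxy-3,5-bis(methoxymethoxy)-2-(trimethylsilyl)phenyl N-(propan-2-yl)carbamate F6. Carbamate cleavage with DBU and Et2NH in MeCN followed by PhNTf2 gives 27.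

Further compounds
F1 | step 16 | 2-bromo-4-methoxy-3,5-bis(methoxymethoxy)phenyl 2,3-dimethoxy-3-Ar-prop-2-enoate | COCOc1cc(OC(=O)C(OC)=C(OC)c2cc(CC=C(C)C)c(OCOC)c(CC[C@H](C)COC(c3ccccc3)(c3ccccc3)c3ccccc3)c2)c(Br)c(OCOC)c1OC
F2 | step 16 | lithium 2-(2,3-dimethoxy-3-Ar-prop-2-enoyl)-4-methoxy-3,5-bis(methoxymethoxy)phenoxide | [Li+].[O-]c1cc(OCOC)c(OC)c(OCOC)c1C(=O)C(OC)=C(OC)c1cc(CC=C(C)C)c(OCOC)c(CC[C@H](C)COC(c2ccccc2)(c2ccccc2)c2ccccc2)c1
F3 | step 10 | prop-2-en-1-yl 2-methoxy-3-Ar-3-(tosyloxy)prop-2-enoate | C=CCOC(=O)C(OC)=C(OS(=O)(=O)c1ccc(C)cc1)c1cc(CC=C(C)C)c(OCOC)c(CC[C@H](C)COC(c2ccccc2)(c2ccccc2)c2ccccc2)c1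
F4 | step 10 | methyl 2,3-dimethoxy-3-Ar-prop-2-enoate | COC(=O)C(OC)=C(OC)c1cc(CC=C(C)C)c(OCOC)c(CC[C@H](C)COC(c2ccccc2)(c2ccccc2)c2ccccc2)c1
F5 | step 14 | 4-methoxy-3,5-bis(methoxymethoxy)phenyl N-(propan-2-yl)carbamate | CC(C)NC(=O)Oc1cc(OCOC)c(OC)c(OCOC)c1
F6 | step 14 | 4-methoxy-3,5-bis(methoxymethoxy)-2-(trimethylsilyl)phenyl N-(propan-2-yl)carbamate | CC(C)NC(=O)Oc1cc(OCOC)c(OC)c(OCOC)c1[Si](C)(C)C
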